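**Assumption:** the target SMILES has no stereocentre or stereodescriptor, and the 18-membered marchantin-type ring is taken to be conformationally mobile (no isolable atropisomers). The compound is therefore achiral and no stereocontrol is needed.

## Retrosynthetic overview

1. The macrocycle is closed last, at the quinone C–O(ring D) bond, by intramolecular phenoxide addition–elimination on fluoroquinone 11 (the proposed new step).
2. 11 comes from mild oxidation of fluorohydroquinone 10, which comes from BBr3 demethylation of the open-chain tetramethyl ether 9.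
3. 9 comes from hydroboration of styrene 8 and sp3–sp2 Suzuki coupling with iodide 2 (quinone-ring precursor, from ortho-lithiation of 1).
4. 8 comes from aldehyde 7, made by SNAr of phenol 5 with 4-fluorobenzaldehyde (ring B); 5 comes from B-alkyl Suzuki coupling of 3-vinylanisole (ring D) with 5-bromo-2-methoxyphenol (ring C).
5. Ring order: all four six-membered rings are purchased; the quinone is unveiled in step 7; the 18-membered ring is the only ring formed (step 8).

## Route

**Step 1**
Reactants: 1, 2-fluoro-1,4-dimethoxybenzene
Product: 2, 2-fluoro-3-iodo-1,4-dimethoxybenzene (iodine on the carbon between F and OMe)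
Conditions: n-BuLi, THF, −78 °C, 1 h; then I2, −78 °C → rt
Reagents that add atoms: iodine, II
Why: Directed ortho-lithiation occurs at the only C–H flanked by both F and OMe (the most acidic site); the aryllithium is stable to benzyne formation at −78 °C and is trapped by I2.

**Step 2**
Reactants: 3, 3-vinylanisole (1-ethenyl-3-methoxybenzene); 4, 5-bromo-2-methoxyphenol
Product: 5, 2-methoxy-5-[2-(3-methoxyphenyl)ethyl]phenol
Conditions: 3 (1.3 equiv), 9-BBN, THF, 0 °C → rt; then 4, Pd(OAc)2/SPhos, K3PO4 (4 equiv), THF/H2O, 65 °C
Reagents that add atoms: none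
Why: Anti-Markovnikov hydroboration of the styrene followed by B-alkyl Suzuki–Miyaura coupling gives the saturated bibenzyl bridge directly; the free phenol only consumes one extra equivalent of base.

**Step 3**
Reactants: 5; 6, 4-fluorobenzaldehyde
Product: 7, 4-{2-methoxy-5-[2-(3-methoxyphenyl)ethyl]phenoxy}benzaldehyde
Conditions: K2CO3, DMF, 120 °C
Reagents that add atoms: none
Why: SNAr of the phenoxide on the para-formyl-activated aryl fluoride, the standard diaryl-ether construction for isovanillin-type phenols.

**Step 4**
Reactants: 7
Product: 8, 2-(4-ethenylphenoxy)-1-methoxy-4-[2-(3-methoxyphenyl)ethyl]benzene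
Conditions: Ph3PCH3Br, KOtBu, THF, 0 °C → rt
Reagents that add atoms: methyltriphenylphosphonium bromide, C[P+](c1ccccc1)(c1ccccc1)c1ccccc1.[Br-]
Why: Wittig methylenation of an aryl aldehyde; nothing else in the molecule is base-sensitive.

**Step 5**
Reactants: 8; 2
Product: 9, 2-fluoro-1,4-dimethoxy-3-[2-(4-{2-methoxy-5-[2-(3-methoxyphenyl)ethyl]phenoxy}phenyl)ethyl]benzene
Conditions: 8, 9-BBN, THF, rt; then 2 (1.2 equiv), Pd(OAc)2/SPhos, K3PO4, THF/H2O, 65 °C
Reagents that add atoms: none
Why: Hydroboration / B-alkyl Suzuki–Miyaura coupling; the aryl iodide undergoes fast oxidative addition, SPhos tolerates the two small ortho groups (F, OMe), and the unactivated C–F bond is inert.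

**Step 6**
Reactants: 9
Product: 10, 2-fluoro-3-[2-(4-{2-hydroxy-5-[2-(3-hydroxyphenyl)ethyl]phenoxy}phenyl)ethyl]benzene-1,4-diol
Conditions: BBr3 (8 equiv), CH2Cl2, −78 °C → rt; MeOH then H2O quench, under Ar
Reagents that add atoms: none
Why: Lewis-acid cleavage of all four aryl methyl ethers; the diaryl ether and the aryl C–F bond are stable to BBr3.

**Step 7**
Reactants: 10
Product: 11, 2-fluoro-3-[2-(4-{2-hydroxy-5-[2-(3-hydroxyphenyl)ethyl]phenoxy}phenyl)ethyl]cyclohexa-2,5-diene-1,4-dione
Conditions: Ag2O (2.5 equiv), Na2SO4, Et2O/THF, rt, 30 min; filter through Celite and use at once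
Reagents that add atoms: none
Why: Hydroquinone-to-quinone oxidation under neutral heterogeneous conditions; the hydroquinone is oxidised far more easily than the two monophenols, which are left untouched in a short reaction.

**Step 8**
Reactants: 11
Product: 12, marchantinquinone
Conditions: Cs2CO3 (3 equiv), 4 Å MS, MeCN, 11 added by syringe pump over 12 h to 1 mM final concentration, 0 °C → rt, Ar, dark; AcOH quench
Reagents that add atoms: none
Why: Proposed new method: intramolecular vinylogous acyl substitution (addition–elimination, SNV) macro-etherification of a fluoro-p-benzoquinone, in which the ring-D caesium phenoxide adds to the C–F carbon (the β-carbon of an enone, activated by fluorine) to give an enolate that expels fluoride (E1cB), restoring the quinone and closing the 18-membered ring; this site is the only one that reacts irreversibly, since oxa-Michael addition at the two unsubstituted quinone carbons is reversible without an oxidant, and the ring-C phenoxide cannot reach intramolecularly (it would give a strained 12-membered paracyclophane), so high dilution should funnel material to 12; the closest known reactions are intermolecular displacement of halide from haloquinones by phenoxides and SNAr macrocyclisations of activated aryl fluorides to cyclophane diaryl ethers.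

## Compound list

1 | 2-fluoro-1,4-dimethoxybenzene | COc1ccc(OC)c(F)c1 | starting material
2 | 2-fluoro-3-iodo-1,4-dimethoxybenzene | COc1ccc(OC)c(F)c1I | intermediate
3 | 3-vinylanisole | C=Cc1cccc(OC)c1 | starting material
4 | 5-bromo-2-methoxyphenol | COc1ccc(Br)cc1O | starting material
5 | 2-methoxy-5-[2-(3-methoxyphenyl)ethyl]phenol | COc1cccc(CCc2ccc(OC)c(O)c2)c1 | intermediate
6 | 4-fluorobenzaldehyde | O=Cc1ccc(F)cc1 | starting material
7 | 4-{2-methoxy-5-[2-(3-methoxyphenyl)ethyl]phenoxy}benzaldehyde | COc1cccc(CCc2ccc(OC)c(Oc3ccc(C=O)cc3)c2)c1 | intermediate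
8 | 2-(4-ethenylphenoxy)-1-methoxy-4-[2-(3-methoxyphenyl)ethyl]benzene | COc1cccc(CCc2ccc(OC)c(Oc3ccc(C=C)cc3)c2)c1 | intermediate
9 | 2-fluoro-1,4-dimethoxy-3-[2-(4-{2-methoxy-5-[2-(3-methoxyphenyl)ethyl]phenoxy}phenyl)ethyl]benzene | COc1cccc(CCc2ccc(OC)c(Oc3ccc(CCc4c(OC)ccc(OC)c4F)cc3)c2)c1 | intermediate
10 | 2-fluoro-3-[2-(4-{2-hydroxy-5-[2-(3-hydroxyphenyl)ethyl]phenoxy}phenyl)ethyl]benzene-1,4-diol | Oc1cccc(CCc2ccc(O)c(Oc3ccc(CCc4c(O)ccc(O)c4F)cc3)c2)c1 | intermediate
11 | 2-fluoro-3-[2-(4-{2-hydroxy-5-[2-(3-hydroxyphenyl)ethyl]phenoxy}phenyl)ethyl]cyclohexa-2,5-diene-1,4-dione | Oc1cccc(CCc2ccc(O)c(Oc3ccc(CCC4=C(F)C(=O)C=CC4=O)cc3)c2)c1 | intermediate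
12 | marchantinquinone | O=C1C=CC(=O)C2=C1CCc1ccc(cc1)Oc1cc(ccc1O)CCc1cccc(c1)O2 | target

## Summary

Total step count: 8.
Longest linear sequence: 7 (steps 2–8; step 1 is a one-step side branch).

Three steps most likely to fail:

1. **Step 8 (proposed new macrocyclisation).** Risks are base-induced decomposition of the alkyl-fluoroquinone and oligomerisation. Fallback (known chemistry): form the quinone-ring/ring-D ether first by intermolecular SNAr of a ring-D phenol on 2-fluoro-3,6-dimethoxybenzaldehyde (from 1 with n-BuLi then DMF). Then close the 18-membered ring at the ethylene bridge to ring B by the established high-dilution intramolecular Wittig reaction, hydrogenate (H2, Pd/C), and finish with BBr3 and Ag2O.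
2. **Step 5 (B-alkyl Suzuki on the di-ortho-substituted iodide 2).** Fallback: convert aldehyde 7 to the terminal alkyne (Ohira–Bestmann), couple with 2 by Sonogashira reaction, and hydrogenate the diarylalkyne (H2, Pd/C; the C–F bond survives) to reach the same 9.
3. **Step 2 (B-alkyl Suzuki on an unprotected, electron-rich bromophenol).** Fallback: Wittig olefination of isovanillin with (3-methoxybenzyl)triphenylphosphonium bromide, then H2, Pd/C, to give the same bibenzyl phenol 5.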